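**Retrosynthetic overview**
The strategy rests on the unbranched tether of four CH2 groups (C1 to C4, counted from the benzylic carbon) between the para-hydroxyphenyl ring and the C5 ketone. Cutting its central C2–C3 bond leaves two CH2CH2 halves that each end in a carboxylic acid.
The ketone half, 4-oxoheptadecanoic acid, is a 1,4-dicarbonyl compound and is traced to tetradecanal and methyl acrylate by NHC umpolung (Stetter reaction, C4–C5 bond), followed by saponification.
The arene half is phloretic acid, with the phenol masked as an electron-poor pivalate so that the ring tolerates the anode.
The two acids are joined by anodic decarboxylative radical cross-coupling (mixed Kolbe electrolysis), and the phenol is released last.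
No ring is formed; the bond order is C4–C5, then C2–C3, then O-deprotection, and the target has no stereocentre.

Key step: step 4

**Route**

Step 1
Reactants: 1 tetradecanal; 2 methyl acrylate
Product: 3 methyl 4-oxoheptadecanoate
Conditions: 3-benzyl-5-(2-hydroxyethyl)-4-methylthiazolium chloride (10 mol%), Et3N (0.5 equiv), 1,4-dioxane, 75 °C, N2; 1 added slowly to 2 (1.5 equiv)
Reagents that add atoms: none
Why: In this intermolecular Stetter reaction the thiazol-2-ylidene converts the unbranched aldehyde into a Breslow intermediate (acyl anion equivalent) that adds in conjugate fashion to the unhindered acrylate, and slow addition of the aldehyde to excess acceptor in an aprotic solvent should hold back acyloin formation and transesterification.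

Step 2
Reactants: 3 methyl 4-oxoheptadecanoate
Product: 4 4-oxoheptadecanoic acid
Conditions: LiOH·H2O (2 equiv), THF/H2O 3:1, rt; then 1 M HCl to pH 2; recrystallisation
Reagents that add atoms: lithium hydroxide, [Li+].[OH-]
Why: Ester saponification by acyl–oxygen cleavage should proceed cleanly because the dialkyl ketone is inert to cold aqueous hydroxide and the long-chain keto acid precipitates on acidification.

Step 3
Reactants: 5 3-(4-hydroxyphenyl)propanoic acid (phloretic acid); 6 pivaloyl chloride
Product: 7 3-(4-pivaloyloxyphenyl)propanoic acid
Conditions: NaOH (2.1 equiv), H2O/THF, 0 °C, 6 (1.1 equiv) added dropwise; then 1 M HCl to pH 2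
Reagents that add atoms: none
Why: Under Schotten–Baumann conditions the phenoxide of the dianion is far more nucleophilic than the carboxylate, so O-acylation should give the hindered aryl pivalate, which survives brief contact with cold dilute base and the acidic work-up.

Step 4
Reactants: 4 4-oxoheptadecanoic acid; 7 3-(4-pivaloyloxyphenyl)propanoic acid (3 to 4 equiv)
Product: 8 4-(5-oxooctadecyl)phenyl pivalate
Conditions: undivided cell, smooth Pt foil anode, Pt cathode, KOH (5–10 mol% of total CO2H), MeOH/MeCN, constant current ca. 0.25–0.5 A cm−2, 20–30 °C with cooling; stopped while the electrolyte is still faintly acidic; NaHCO3 wash, chromatography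
Reagents that add atoms: none
Why: In this mixed Kolbe electrolysis both carboxylates are discharged at the Pt anode to acyloxy radicals that lose CO2 within the adsorbed carboxylate layer, and the 3-oxohexadecyl radical from 4 and the 2-(4-pivaloyloxyphenyl)ethyl radical from 7 pair to form the C2–C3 bond at the centre of the tether. The closest known reaction type is the Kolbe cross-coupling of two alkanoic acids, in which levulinic-type 4-oxo acids and 3-arylpropanoic acids are each established partners. No ring is closed and no stereocentre is created. The step needs carboxylate oxidation in preference to arene oxidation, which the electron-withdrawing pivalate on the phenol oxygen, the smooth Pt surface, the weakly acidic medium and the high current density should secure; it also needs cross-pairing over homo-pairing, which the excess of the cheap acid 7 biases statistically. The radical from 4 is primary and not conjugated with the ketone, so further oxidation to a cation is not favoured and a 1,2-acyl shift in it would be degenerate. Ending the electrolysis while free acid remains keeps cathodically formed methoxide buffered and should spare the aryl ester; the symmetrical dimers differ enough in polarity from 8 to be removed on silica.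

Step 5
Reactants: 8 4-(5-oxooctadecyl)phenyl pivalate
Product: 9 1-(4-hydroxyphenyl)octadecan-5-one (target)
Conditions: LiOH·H2O (3 equiv), THF/H2O 3:1, rt to 40 °C; then 1 M HCl to pH 4; NaHCO3 wash
Reagents that add atoms: none
Why: Hydrolysis of the aryl ester is driven by the good phenoxide leaving group, the isolated ketone is untouched by aqueous hydroxide at this temperature, and mild acidification should return the free phenol.

**Compound list**
1 | tetradecanal | CCCCCCCCCCCCCC=O | starting material
2 | methyl acrylate | C=CC(=O)OC | starting material
3 | methyl 4-oxoheptadecanoate | CCCCCCCCCCCCCC(=O)CCC(=O)OC | intermediate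
4 | 4-oxoheptadecanoic acid | CCCCCCCCCCCCCC(=O)CCC(=O)O | intermediate
5 | 3-(4-hydroxyphenyl)propanoic acid (phloretic acid) | OC(=O)CCc1ccc(O)cc1 | starting material
6 | pivaloyl chloride | CC(C)(C)C(=O)Cl | starting material
7 | 3-(4-pivaloyloxyphenyl)propanoic acid | CC(C)(C)C(=O)Oc1ccc(CCC(=O)O)cc1 | intermediate
8 | 4-(5-oxooctadecyl)phenyl pivalate | CCCCCCCCCCCCCC(=O)CCCCc1ccc(OC(=O)C(C)(C)C)cc1 | intermediate
9 | 1-(4-hydroxyphenyl)octadecan-5-one | CCCCCCCCCCCCCC(=O)CCCCc1ccc(O)cc1 | target

Total step count: 5
Longest linear sequence: 4 steps (steps 1, 2, 4, 5)

**Steps most likely to fail**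

Step 4. The electrolysis may suffer from statistical pairing that diverts the keto acid into its own dimer, from overoxidation of the radicals to cations (ether and alkene formation), from fouling of the anode by the long-chain acid, and from methanolysis of the aryl ester once the electrolyte turns basic. The fallback keeps the C2–C3 bond but replaces radical–radical pairing by a reductive decarboxylative Giese addition; it sets out from 7 and 1 and comes back at 8. Acid 7 is condensed with N-hydroxyphthalimide (N,N'-diisopropylcarbodiimide, DMAP cat., CH2Cl2) to give the redox-active ester 1,3-dioxoisoindolin-2-yl 3-(4-pivaloyloxyphenyl)propanoate F1. Aldehyde 1 is treated with vinylmagnesium bromide (THF, −78 to 0 °C) to give racemic hexadec-1-en-3-ol F2, which is oxidised with Dess–Martin periodinane to hexadec-1-en-3-one F3. Irradiating F1 and F3 with blue light in the presence of Ru(bpy)3Cl2 (cat.), Hantzsch ester and iPr2NEt in CH2Cl2 should release the 2-arylethyl radical, which adds to the terminal carbon of the enone; reduction and protonation of the adduct radical then give 8 directly.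

Step 1. Self-condensation of the aliphatic aldehyde to the acyloin and base-induced oligomerisation of the acrylate may outrun the conjugate addition. The fallback builds the 1,4-dicarbonyl array by enolate alkylation; it sets out from 1 and comes back at 4. Roskamp homologation of 1 with ethyl diazoacetate (SnCl2 cat., CH2Cl2, rt) should give ethyl 3-oxohexadecanoate F4. Alkylation of its sodium enolate (NaH, THF) with ethyl bromoacetate gives racemic diethyl 2-tetradecanoylbutanedioate F5. Heating F5 in 6 M HCl/AcOH hydrolyses both esters and decarboxylates the beta-keto acid, giving 4 without passing through 3.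

Step 3. Competing acylation at the carboxylate followed by intermolecular acyl transfer to phenoxide may lead to oligoesters and incomplete O-protection. The fallback masks the acid first; it sets out from 5 and comes back at 7. Selective carboxylate alkylation of 5 with benzyl bromide (KHCO3, DMF, rt; the phenol is not deprotonated) should give benzyl 3-(4-hydroxyphenyl)propanoate F6. Acylation of F6 with 6 (Et3N, DMAP cat., CH2Cl2, 0 °C) gives benzyl 3-(4-pivaloyloxyphenyl)propanoate F7, and hydrogenolysis (H2, Pd/C, EtOAc) removes the benzyl group to give 7.

**Further compounds**
F1 | step 4 | 1,3-dioxoisoindolin-2-yl 3-(4-pivaloyloxyphenyl)propanoate | CC(C)(C)C(=O)Oc1ccc(CCC(=O)ON2C(=O)c3ccccc3C2=O)cc1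
F2 | step 4 | hexadec-1-en-3-ol (racemic) | CCCCCCCCCCCCCC(O)C=C
F3 | step 4 | hexadec-1-en-3-one | CCCCCCCCCCCCCC(=O)C=C
F4 | step 1 | ethyl 3-oxohexadecanoate | CCCCCCCCCCCCCC(=O)CC(=O)OCC
F5 | step 1 | diethyl 2-tetradecanoylbutanedioate (racemic) | CCCCCCCCCCCCCC(=O)C(CC(=O)OCC)C(=O)OCC
F6 | step 3 | benzyl 3-(4-hydroxyphenyl)propanoate | O=C(CCc1ccc(O)cc1)OCc1ccccc1
F7 | step 3 | benzyl 3-(4-pivaloyloxyphenyl)propanoate | CC(C)(C)C(=O)Oc1ccc(CCC(=O)OCc2ccccc2)cc1
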